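**Retrosynthetic overview**
1. The target is a fully substituted 2,5-dihydroxy-1,4-benzoquinone. The one strategic cut is the bond between C1 of the henicosyl chain and ring carbon C6, leading back to 2,5-dihydroxy-3-methyl-1,4-benzoquinone and a henicosyl radical.
2. The radical comes from docosanoic acid: loss of CO2 from this cheap C22 fatty acid gives exactly the C21 chain, with no prior functional-group work on the chain.
3. Enabling feature: in the quinone precursor, C6 is the only hydrogen-bearing ring carbon and sits between the C1 carbonyl and the enolic C5–OH. A radical adding there gives a C5 radical stabilised by its OH and the C4 carbonyl, and the product has no ring C–H left for a second alkylation.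
4. The quinone partner is made from 1,2,4,5-tetramethoxybenzene by ortho-lithiation/methylation, oxidative demethylation to the para-quinone and hydrolysis of both vinylogous esters. No ring is formed in the route; the single six-membered carbocycle is carried through from the starting arene.
5. The coupling is placed last and runs on the unprotected hydroxyquinone, so nothing has to be removed afterwards.

Key step: step 4

Remark: the target has no stereocentre and no stereogenic double bond; it is made as the 2,5-dihydroxy-1,4-benzoquinone tautomer drawn in the given SMILES.

**Route**

Step 1
Reactants: 1 1,2,4,5-tetramethoxybenzene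
Product: 3 1,2,4,5-tetramethoxy-3-methylbenzene, via tetramethoxyphenyllithium 2 (not isolated)
Conditions: n-BuLi (1.1 equiv), TMEDA, THF, 0 °C to rt; then MeI, −78 °C to rt
Reagents that add atoms: iodomethane (MeI), CI
Why: Directed ortho-metalation, in which the ring C–H flanked by two methoxy groups is deprotonated by n-BuLi/TMEDA and the aryllithium is trapped by SN2 methylation, the near-stoichiometric amount of base holding the reaction at mono-methylation.

Step 2
Reactants: 3 1,2,4,5-tetramethoxy-3-methylbenzene
Product: 4 2,5-dimethoxy-3-methyl-1,4-benzoquinone
Conditions: (NH4)2Ce(NO3)6 (2.5 equiv), MeCN/H2O (2:1), 0 °C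
Reagents that add atoms: water, O
Why: Oxidative demethylation of a para-dimethoxyarene by tetravalent cerium (two one-electron oxidations, attack of water, loss of methanol), where either para pair of methoxy groups leads to the same quinone by symmetry and the other two remain as vinylogous esters.

Step 3
Reactants: 4 2,5-dimethoxy-3-methyl-1,4-benzoquinone
Product: 5 2,5-dihydroxy-3-methyl-1,4-benzoquinone
Conditions: 2 M NaOH aq, 1,4-dioxane, 60 °C; then 2 M HCl to pH 1
Reagents that add atoms: sodium hydroxide, [Na+].[OH-]
Why: Saponification of the two vinylogous esters by addition–elimination of hydroxide at C2 and C5, giving the base-stable dianion of the dihydroxyquinone, which is protonated on acidification.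

Step 4
Reactants: 5 2,5-dihydroxy-3-methyl-1,4-benzoquinone; 6 docosanoic acid
Product: 8 2,5-dihydroxy-3-henicosyl-6-methyl-1,4-benzoquinone (target), via henicosyl radical 7 (not isolated)
Conditions: AgNO3 (0.3 equiv), (NH4)2S2O8 (2 equiv, added slowly in H2O), 6 (2.5 equiv), MeCN/H2O (2:1), 75 °C
Reagents that add atoms: none
Why: Peroxydisulfate oxidises monovalent silver to divalent silver, which oxidises the carboxylate of 6 to an acyloxy radical that loses CO2 to give the primary radical 7; this nucleophilic radical adds to C6 of the electron-poor quinone 5, the adduct radical at C5 (stabilised by its OH and the C4 carbonyl) is oxidised by divalent silver or peroxydisulfate, and loss of the C6 proton returns the hydroxyquinone. The closest known reaction type is the silver/peroxydisulfate decarboxylative alkylation of quinones (Jacobsen–Torssell reaction, a Minisci-type radical C–H alkylation), established for 2-hydroxy-1,4-naphthoquinone at the carbon next to C–OH, together with the thermal diacyl peroxide alkylation of 2,5-dihydroxy-1,4-benzoquinones at the same kind of carbon. No ring is closed and no stereocentre is formed. The step needs site selectivity and mono-alkylation: C6 is the only unsubstituted ring carbon of 5 and the product has no ring C–H left, so a single regioisomer and no over-alkylation are expected. Attack at carbon and not at oxygen follows from the polarity match between the nucleophilic alkyl radical and the enone carbon, and the acid released from the oxidant keeps 5 protonated and therefore electrophilic. The excess of the cheap acid 6 should make up for radical dimerisation and hydrogen abstraction from the solvent.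

**Compound list**
1 | 1,2,4,5-tetramethoxybenzene | COc1cc(OC)c(OC)cc1OC | starting material
2 | (2,3,5,6-tetramethoxyphenyl)lithium | [Li]c1c(OC)c(OC)cc(OC)c1OC | intermediate
3 | 1,2,4,5-tetramethoxy-3-methylbenzene | Cc1c(OC)c(OC)cc(OC)c1OC | intermediate
4 | 2,5-dimethoxy-3-methyl-1,4-benzoquinone | COC1=CC(=O)C(OC)=C(C)C1=O | intermediate
5 | 2,5-dihydroxy-3-methyl-1,4-benzoquinone | CC1=C(O)C(=O)C=C(O)C1=O | intermediate
6 | docosanoic acid | CCCCCCCCCCCCCCCCCCCCCC(=O)O | starting material
7 | henicosan-1-yl radical | CCCCCCCCCCCCCCCCCCCC[CH2] | intermediate
8 | 2,5-dihydroxy-3-henicosyl-6-methyl-1,4-benzoquinone | CCCCCCCCCCCCCCCCCCCCCC1=C(O)C(=O)C(C)=C(O)C1=O | target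

**Step count and risks**
Total steps: 4. Longest linear sequence: 4 steps (1 → 3 → 4 → 5 → 8); docosanoic acid 6 enters as purchased.

Steps most likely to fail, riskiest first:

Step 4. What may go wrong: oxidative degradation of the electron-rich hydroxyquinone by the peroxydisulfate/silver system, and poor capture of the radical because the C22 acid is sparingly soluble in aqueous acetonitrile, so that radical dimerisation and hydrogen abstraction win. Fallback (polar three-component reductive alkylation in place of the radical coupling): it sets out from 5 and comes back at 8. Commercial henicosan-1-ol (CCCCCCCCCCCCCCCCCCCCCO) is oxidised with Dess–Martin periodinane in CH2Cl2 to henicosanal F1. Compound 5, henicosanal F1 and diethyl 1,4-dihydro-2,6-dimethylpyridine-3,5-dicarboxylate (Hantzsch ester) are then stirred with catalytic L-proline in CH2Cl2 at rt. Knoevenagel condensation at C6 should give the henicosylidene trione F2 (not isolated, alkene geometry not defined), and conjugate hydride transfer from the Hantzsch ester followed by tautomerisation should give 8 directly.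

Step 2. What may go wrong: over-oxidation of the arene radical cation, its oxidative dimerisation to biaryl-type products, or oxidation at the benzylic methyl group. Fallback (demethylation and autoxidation in place of oxidative demethylation): it sets out from 3 and comes back at 5, bypassing 4 and step 3. Exhaustive demethylation of 3 with BBr3 in CH2Cl2 (−78 °C to rt) should give 3-methylbenzene-1,2,4,5-tetrol F3. Aeration of this in aqueous NaHCO3 followed by acidification should give 5, since tetrahydroxybenzenes autoxidise readily to 2,5-dihydroxy-1,4-benzoquinones.

Step 1. What may go wrong: incomplete lithiation or a second lithiation, giving a mixture of unmethylated, mono- and dimethylated arenes that is hard to separate. Fallback (halogenation and cross-coupling in place of metalation/alkylation): it sets out from 1 and comes back at 3. Monobromination of 1 with NBS in MeCN at 0 °C should give 3-bromo-1,2,4,5-tetramethoxybenzene F4, which can be freed from starting material and dibromide by crystallisation. Suzuki–Miyaura methylation with trimethylboroxine, Pd(OAc)2/SPhos and K2CO3 in dioxane/H2O at 90 °C should then give 3.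

**Further compounds**
F1 | step 4 | henicosanal | CCCCCCCCCCCCCCCCCCCCC=O
F2 | step 4 | 3-henicosylidene-5-hydroxy-6-methylcyclohex-5-ene-1,2,4-trione (alkene geometry not defined) | CCCCCCCCCCCCCCCCCCCCC=C1C(=O)C(O)=C(C)C(=O)C1=O
F3 | step 2 | 3-methylbenzene-1,2,4,5-tetrol | Cc1c(O)c(O)cc(O)c1O
F4 | step 1 | 3-bromo-1,2,4,5-tetramethoxybenzene | Brc1c(OC)c(OC)cc(OC)c1OC
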